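Unit A, the 7-hydroxy-6,8-dimethoxycoumarin half, has a benzene ring with oxygen on four adjacent carbons (C6, C7, C8, C8a), which is the substitution pattern of squaric acid. Only C5 and C4a have to be added. The route therefore rests on forming the C8a–C4a bond. A squarate-derived 4-alkenyl-2,3,4-trimethoxycyclobutenone, whose alkene terminus carries a masked formyl group, is heated. Ring opening to a dienylketene and 6π closure should give the whole arene in one operation as a salicylaldehyde acetal, with its only free hydroxyl on C8a next to the future C4. Unmasking, cleavage of the C7 methyl ether and a Perkin condensation with an isofraxidin-derived aryloxyacetic acid then complete the pyranone ring and the ether link.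

Key step: step 3

Remark: the target is achiral; cyclobutenone 6 and dienone 8 are racemic and their stereocentres are destroyed in step 3, so only the E alkene geometry of 2, 4, 5 and 6 has to be carried.

Step 1
Reactants: 1 3,3-diethoxyprop-1-yne
Product: 2 (E)-tributyl(3,3-diethoxyprop-1-en-1-yl)stannane
Conditions: Bu3SnH (1.1 equiv), AIBN (cat.), neat, 85 °C
Reagents that add atoms: tributyltin hydride, CCCC[SnH](CCCC)CCCC
Why: Radical hydrostannylation of a terminal alkyne puts tin on the terminal carbon, and reversible stannyl-radical addition under a slight excess of hydride should equilibrate the adduct to the E alkene, while any residual Z isomer would converge on the same arene in step 3.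

Step 2
Reactants: 2 (E)-tributyl(3,3-diethoxyprop-1-en-1-yl)stannane; 3 dimethyl squarate
Product: 6 4-[(E)-3,3-diethoxyprop-1-en-1-yl]-2,3,4-trimethoxycyclobut-2-en-1-one (racemic), via alkenyllithium 4 (not isolated), via lithium alkoxide 5 (not isolated)
Conditions: n-BuLi, THF, −78 °C; cannulated into 3, THF, −78 °C; then MeOTf, −78 → 0 °C; aq. NaHCO3
Reagents that add atoms: methyl trifluoromethanesulfonate, COS(=O)(=O)C(F)(F)F
Why: Tin–lithium exchange proceeds with retention of alkene geometry, 1,2-addition of the alkenyllithium to one of the two equivalent carbonyl groups of the symmetric squarate raises no regiochemical question and stops at mono-addition, and O-methylation of the tertiary lithium alkoxide with methyl triflate is the standard trapping for such adducts; the new quaternary centre forms as a racemate.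

Step 3
Reactants: 6 4-[(E)-3,3-diethoxyprop-1-en-1-yl]-2,3,4-trimethoxycyclobut-2-en-1-one
Product: 9 2-(diethoxymethyl)-4,5,6-trimethoxyphenol (2-hydroxy-3,4,5-trimethoxybenzaldehyde diethyl acetal), via dienylketene 7 (not isolated), via cyclohexadienone 8 (not isolated)
Conditions: toluene (0.02 M, degassed), 110 °C, Ar, base-washed glassware
Reagents that add atoms: none
Why: Heating opens the cyclobutenone by a conrotatory 4π electrocyclic reaction in which the C4 methoxy donor turns outward, so the alkenyl arm sits cis to the ketene in dienylketene 7. A thermally allowed disrotatory 6π electrocyclisation then joins the ketene carbon (future C8a) to the alkene terminus (future C4a), closing the six-membered carbocycle as cyclohexadienone 8, and enolisation driven by aromatisation gives phenol 9. The closest known reaction type is the Moore rearrangement of squarate-derived 4-alkenyl-4-alkoxycyclobutenones to polyoxygenated phenols. No stereocentre survives, since the quaternary carbon of 6 becomes sp2 on ring opening and the transient sp3 carbon of 8 is lost on tautomerisation. The selectivity needed is the torquoselectivity of the ring opening, which is secured by the strong outward preference of a C4 alkoxy group and backed by the reversibility of the unproductive opening, and the E alkene keeps the acetal on the outside of the closing termini. Because the squarate was symmetric, its four oxygenated carbons can map onto C6, C7, C8 and C8a in only one way, which leaves the free hydroxyl on C8a beside the masked formyl carbon.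

Step 4
Reactants: 9 2-(diethoxymethyl)-4,5,6-trimethoxyphenol
Product: 10 2-hydroxy-3,4,5-trimethoxybenzaldehyde
Conditions: 1 M aq. HCl, THF, 0 °C → rt
Reagents that add atoms: water, O
Why: Acid-catalysed acetal hydrolysis of a benzylic acetal is fast under mild conditions that leave aryl methyl ethers untouched, and the resulting aldehyde is stabilised by a hydrogen bond to the ortho hydroxyl.

Step 5
Reactants: 10 2-hydroxy-3,4,5-trimethoxybenzaldehyde
Product: 11 2,4-dihydroxy-3,5-dimethoxybenzaldehyde
Conditions: LiCl (5 equiv), DMF, 150 °C; then 1 M aq. HCl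
Reagents that add atoms: none
Why: Nucleophilic demethylation of an aryl methyl ether by chloride (SN2 at methyl) needs a conjugated acceptor, and only the 4-methoxy group is para to the formyl group and also flanked and twisted out of plane by two neighbours, whereas the 3- and 5-methoxy groups are meta and unactivated, as in the conversion of 3,4,5-trimethoxybenzaldehyde to syringaldehyde.

Step 6
Reactants: 12 isofraxidin
Product: 13 tert-butyl 2-[(6,8-dimethoxy-2-oxo-2H-chromen-7-yl)oxy]acetate
Conditions: BrCH2CO2t-Bu, K2CO3, DMF, 50 °C
Reagents that add atoms: tert-butyl bromoacetate, CC(C)(C)OC(=O)CBr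
Why: Williamson etherification of the acidic 7-hydroxyl with a reactive α-bromo ester under carbonate conditions should not open the lactone.

Step 7
Reactants: 13 tert-butyl 2-[(6,8-dimethoxy-2-oxo-2H-chromen-7-yl)oxy]acetate
Product: 14 2-[(6,8-dimethoxy-2-oxo-2H-chromen-7-yl)oxy]acetic acid
Conditions: TFA, CH2Cl2, rt
Reagents that add atoms: none
Why: Acidolysis of the tert-butyl ester (loss of 2-methylpropene) frees the acid without the aqueous base that would open the coumarin lactone.

Step 8
Reactants: 11 2,4-dihydroxy-3,5-dimethoxybenzaldehyde; 14 2-[(6,8-dimethoxy-2-oxo-2H-chromen-7-yl)oxy]acetic acid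
Product: 16 3-[(6,8-dimethoxy-2-oxo-2H-chromen-7-yl)oxy]-6,8-dimethoxy-2-oxo-2H-chromen-7-yl acetate, via aryl ester 15 (not isolated)
Conditions: Ac2O, KOAc, 140 °C
Reagents that add atoms: acetic anhydride, CC(=O)OC(C)=O
Why: In this Perkin (Oglialoro) coumarin synthesis the acid is activated as a mixed anhydride and transferred to the ortho phenol, the α-aryloxy ester enolate adds intramolecularly to the formyl group and dehydration forms the C3–C4 double bond of the pyranone, while the anhydride caps the 7-hydroxyl as its acetate.

Step 9
Reactants: 16 3-[(6,8-dimethoxy-2-oxo-2H-chromen-7-yl)oxy]-6,8-dimethoxy-2-oxo-2H-chromen-7-yl acetate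
Product: 17 7-hydroxy-3-[(6,8-dimethoxy-2-oxo-2H-chromen-7-yl)oxy]-6,8-dimethoxy-2H-chromen-2-one (CNP0278842.0)
Conditions: HCl (1.25 M in MeOH), 50 °C
Reagents that add atoms: none
Why: Acid-catalysed transesterification removes the aryl acetate, and both lactones, the aryl methyl ethers and the C3 aryl ether should be stable to dilute methanolic acid.

Compound list
1 | 3,3-diethoxyprop-1-yne | CCOC(OCC)C#C | starting material
2 | (E)-tributyl(3,3-diethoxyprop-1-en-1-yl)stannane | CCCC[Sn](CCCC)(CCCC)/C=C/C(OCC)OCC | intermediate
3 | dimethyl squarate (3,4-dimethoxycyclobut-3-ene-1,2-dione) | COC1=C(OC)C(=O)C1=O | starting material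
4 | (E)-(3,3-diethoxyprop-1-en-1-yl)lithium | [Li]/C=C/C(OCC)OCC | intermediate
5 | lithium 1-[(E)-3,3-diethoxyprop-1-en-1-yl]-2,3-dimethoxy-4-oxocyclobut-2-en-1-olate (racemic) | [Li]OC1(/C=C/C(OCC)OCC)C(OC)=C(OC)C1=O | intermediate
6 | 4-[(E)-3,3-diethoxyprop-1-en-1-yl]-2,3,4-trimethoxycyclobut-2-en-1-one (racemic) | CCOC(OCC)/C=C/C1(OC)C(OC)=C(OC)C1=O | intermediate
7 | (3Z,5E)-7,7-diethoxy-2,3,4-trimethoxyhepta-1,3,5-trien-1-one | O=C=C(OC)/C(OC)=C(OC)\C=C\C(OCC)OCC | intermediate
8 | 6-(diethoxymethyl)-2,3,4-trimethoxycyclohexa-2,4-dien-1-one (racemic) | CCOC(OCC)C1C=C(OC)C(OC)=C(OC)C1=O | intermediate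
9 | 2-(diethoxymethyl)-4,5,6-trimethoxyphenol | CCOC(OCC)c1cc(OC)c(OC)c(OC)c1O | intermediate
10 | 2-hydroxy-3,4,5-trimethoxybenzaldehyde | COc1cc(C=O)c(O)c(OC)c1OC | intermediate
11 | 2,4-dihydroxy-3,5-dimethoxybenzaldehyde | COc1cc(C=O)c(O)c(OC)c1O | intermediate
12 | isofraxidin (7-hydroxy-6,8-dimethoxy-2H-chromen-2-one) | COc1cc2ccc(=O)oc2c(OC)c1O | starting material
13 | tert-butyl 2-[(6,8-dimethoxy-2-oxo-2H-chromen-7-yl)oxy]acetate | COc1cc2ccc(=O)oc2c(OC)c1OCC(=O)OC(C)(C)C | intermediate
14 | 2-[(6,8-dimethoxy-2-oxo-2H-chromen-7-yl)oxy]acetic acid | COc1cc2ccc(=O)oc2c(OC)c1OCC(=O)O | intermediate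
15 | 3-acetoxy-6-formyl-2,4-dimethoxyphenyl 2-[(6,8-dimethoxy-2-oxo-2H-chromen-7-yl)oxy]acetate | COc1cc(C=O)c(OC(=O)COc2c(OC)cc3ccc(=O)oc3c2OC)c(OC)c1OC(C)=O | intermediate
16 | 3-[(6,8-dimethoxy-2-oxo-2H-chromen-7-yl)oxy]-6,8-dimethoxy-2-oxo-2H-chromen-7-yl acetate | COc1cc2cc(Oc3c(OC)cc4ccc(=O)oc4c3OC)c(=O)oc2c(OC)c1OC(C)=O | intermediate
17 | 7-hydroxy-3-[(6,8-dimethoxy-2-oxo-2H-chromen-7-yl)oxy]-6,8-dimethoxy-2H-chromen-2-one | COc1cc2cc(Oc3c(OC)cc4ccc(=O)oc4c3OC)c(=O)oc2c(OC)c1O | target

Total step count: 9. Longest linear sequence: 7 steps (steps 1, 2, 3, 4, 5, 8, 9); steps 6 and 7 form a two-step branch from isofraxidin that joins at step 8.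

Steps most likely to fail

Step 5. Chloride attack may be slow on the electron-rich, hydrogen-bonded salicylaldehyde. Prolonged heating could then erode the preference for the para methyl group or degrade the aldehyde. The fallback sets out from 10 and comes back at 11. The phenol of 10 is capped with 2-bromopropane and K2CO3 in DMF to give 2-isopropoxy-3,4,5-trimethoxybenzaldehyde F1, which has no acidic proton. NaSEt in DMF at 100 °C should then remove only the methyl group para to the formyl group, because thiolate SN2 attack on the secondary isopropyl carbon is far slower, to give 4-hydroxy-2-isopropoxy-3,5-dimethoxybenzaldehyde F2. BCl3 in CH2Cl2 at −78 to 0 °C cleaves an isopropyl aryl ether next to a carbonyl group much faster than methyl ethers and should return 11.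

Step 8. At 140 °C, tar formation from the electron-rich aldehyde and decay of the aryloxyacetic acid may outrun acyl transfer and cyclisation. The fallback sets out from 11 and 14 and comes back at 16, with the acylation and the ring closure separated. The non-chelated 4-hydroxyl of 11 is acetylated with one equivalent of Ac2O and Et3N in CH2Cl2 at 0 °C to give 4-formyl-3-hydroxy-2,6-dimethoxyphenyl acetate F3. The remaining phenol is esterified with acid 14 (EDC·HCl, DMAP, CH2Cl2) to give ester 15, which is isolated this time. DBU in MeCN at 60 °C should then effect the intramolecular Knoevenagel condensation and dehydration to 16.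

Step 3. The freshly formed phenol 9 may lose ethanol from its ortho acetal at 110 °C and the resulting ortho-quinone methide may oligomerise; acid traces may also scramble the acetal. The fallback sets out from 3 and comes back at 10, leaving the formyl carbon out of the annulation. Vinyllithium (from tributyl(vinyl)stannane and n-BuLi, THF, −78 °C) is added to 3 and the alkoxide is trapped with MeOTf to give racemic 2,3,4-trimethoxy-4-vinylcyclobut-2-en-1-one F4. The same thermal rearrangement in toluene at 110 °C should give 2,3,4-trimethoxyphenol F5. Magnesium-mediated ortho-formylation (MgCl2, Et3N, paraformaldehyde, MeCN, reflux) can occur only at the single free ortho position and should give 10.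

Further compounds
F1 | step 5 | 2-isopropoxy-3,4,5-trimethoxybenzaldehyde | COc1cc(C=O)c(OC(C)C)c(OC)c1OC
F2 | step 5 | 4-hydroxy-2-isopropoxy-3,5-dimethoxybenzaldehyde | COc1cc(C=O)c(OC(C)C)c(OC)c1O
F3 | step 8 | 4-formyl-3-hydroxy-2,6-dimethoxyphenyl acetate | COc1cc(C=O)c(O)c(OC)c1OC(C)=O
F4 | step 3 | 2,3,4-trimethoxy-4-vinylcyclobut-2-en-1-one (racemic) | C=CC1(OC)C(OC)=C(OC)C1=O
F5 | step 3 | 2,3,4-trimethoxyphenol | COc1ccc(O)c(OC)c1OC
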